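**Plan**

1. Positions follow germacranolide numbering: ring A is the ten-membered carbocycle C1–C10, ring B the butenolide C6–O–C12(=O)–C11=C7, C13 the acetoxymethyl carbon. The enabling feature is that C7=C11 of ring B is flanked by the oxygenated carbons C8 and C13 (a but-2-yne-1,4-diol imprint), that C6–O and C12=O are the imprint of an aldehyde and CO, and that C6–C7 is the bond shared by rings A and B.
2. Retrosynthesis: remove the three esters (C8 angelate, C10 and C13 acetates) and return the C1 ketone to a silyl-protected carbinol; then cut rings A and B together through C6–C7 and C11–C12 (and O6–C12) to a linear 4,5-epoxy ynal plus CO.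
3. The linear chain is cut at C2–C3 (methyl ketone enolate plus allylic bromide) and at C7–C8 (acyl–alkyne coupling), back to (R)-citramalic acid, a propargyl silyl ether and prenyl acetate.
4. Forward: C8–C9–C10–C1 comes from citramalic acid, then the alkyne, then the C2–C6 arm, then the oxirane. One nickel/CO event closes ring A and ring B together; oxidation at C1 and the three esters come last.
5. Stereochemistry: C10 is bought ((R)-citramalic acid); C8 is set by Noyori transfer hydrogenation; C4/C5 by Sharpless epoxidation; C6 is relayed from C5 under macrocyclic control in the key step. The C1 carbinol is temporary.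

Key step: step 15

Assumption: prenyl acetate, (R)-citramalic acid, the TBDPS ether of propargyl alcohol and angelic acid are taken as commercial. The C1 carbinol is drawn as 1R, the sense expected from the (S)-oxazaborolidine; its configuration is erased in step 17.

**Route**

Step 1
Reactants: 1 prenyl acetate (3-methylbut-2-en-1-yl acetate)
Product: 2 (E)-4-hydroxy-3-methylbut-2-en-1-yl acetate
Conditions: SeO2 (cat.), t-BuOOH, CH2Cl2, 25 °C
Reagents that add atoms: tert-butyl hydroperoxide, CC(C)(C)OO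
Why: Selenium dioxide allylic oxidation (ene reaction, then [2,3]-sigmatropic shift) should oxidise the methyl group trans to the chain, which fixes the E geometry of the future C4–C5 unit.

Step 2
Reactants: 2 (E)-4-hydroxy-3-methylbut-2-en-1-yl acetate
Product: 3 (E)-4-bromo-3-methylbut-2-en-1-yl acetate
Conditions: CBr4, PPh3, CH2Cl2, 0 °C
Reagents that add atoms: carbon tetrabromide, BrC(Br)(Br)Br
Why: Appel bromination of the primary allylic alcohol should proceed without allylic transposition at low temperature and leaves the acetate untouched.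

Step 3
Reactants: 4 (R)-citramalic acid
Product: 5 2-[(4R)-2,2,4-trimethyl-5-oxo-1,3-dioxolan-4-yl]acetic acid
Conditions: 2,2-dimethoxypropane, PPTS (cat.), 25 °C
Reagents that add atoms: 2,2-dimethoxypropane, COC(C)(C)OC
Why: Acid-catalysed acetalisation ties the tertiary hydroxyl and its own carboxyl into the five-membered dioxolanone (favoured over the six-membered alternative) and leaves the C8 carboxyl free; C10 comes unchanged from the chiral pool.

Step 4
Reactants: 5 2-[(4R)-2,2,4-trimethyl-5-oxo-1,3-dioxolan-4-yl]acetic acid; 6 tert-butyl(diphenyl)(prop-2-yn-1-yloxy)silane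
Product: 8 (5R)-5-[5-(tert-butyldiphenylsilyloxy)-2-oxopent-3-yn-1-yl]-2,2,5-trimethyl-1,3-dioxolan-4-one, via acid chloride 7 (not isolated)
Conditions: (COCl)2, DMF (cat.), CH2Cl2, 0 → 25 °C, evaporate; then 6, PdCl2(PPh3)2 (cat.), CuI (cat.), Et3N, THF, 25 °C
Reagents that add atoms: oxalyl chloride, O=C(Cl)C(Cl)=O (chlorine of 7 only)
Why: Acid chloride formation followed by acyl Sonogashira coupling should make the C7–C8 bond and give the ynone without touching the dioxolanone.

Step 5
Reactants: 8 the ynone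
Product: 9 (5R)-5-[(2S)-5-(tert-butyldiphenylsilyloxy)-2-hydroxypent-3-yn-1-yl]-2,2,5-trimethyl-1,3-dioxolan-4-one
Conditions: Ru[(S,S)-TsDPEN](p-cymene) (cat.), i-PrOH, 25 °C (TsDPEN = N-tosyl-1,2-diphenylethylenediamine)
Reagents that add atoms: none
Why: Noyori asymmetric transfer hydrogenation of an ynone is catalyst-controlled, and the (S,S) catalyst should give the (S)-propargylic alcohol (C8) whatever the remote C10 centre.

Step 6
Reactants: 9 the propargylic alcohol
Product: 10 (2R,4S)-7-(tert-butyldiphenylsilyloxy)-2,4-dihydroxy-N-methoxy-N,2-dimethylhept-5-ynamide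
Conditions: MeNHOMe·HCl, i-PrMgCl, THF, −20 → 0 °C
Reagents that add atoms: N,O-dimethylhydroxylamine hydrochloride, CNOC.Cl
Why: The chloromagnesium amide opens the activated dioxolanone ester (Weinreb amide formation), releasing acetone and both hydroxyls.

Step 7
Reactants: 10 the dihydroxy Weinreb amide
Product: 12 (2R,4S)-4-(tert-butyldimethylsilyloxy)-7-(tert-butyldiphenylsilyloxy)-N-methoxy-N,2-dimethyl-2-(triethylsilyloxy)hept-5-ynamide, via mono-TBS ether 11 (not isolated)
Conditions: TBSOTf (1.05 equiv), 2,6-lutidine, CH2Cl2, −78 °C; then TESOTf, −78 → 0 °C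
Reagents that add atoms: tert-butyldimethylsilyl triflate, CC(C)(C)[Si](C)(C)OS(=O)(=O)C(F)(F)F; triethylsilyl triflate, CC[Si](CC)(CC)OS(=O)(=O)C(F)(F)F
Why: The unhindered secondary propargylic hydroxyl should be silylated first and the tertiary one second, which gives O8 and O10 different silyl groups in one flask and stops relactonisation of the γ-hydroxy amide.

Step 8
Reactants: 12 the bis-silylated Weinreb amide
Product: 13 (3R,5S)-5-(tert-butyldimethylsilyloxy)-8-(tert-butyldiphenylsilyloxy)-3-methyl-3-(triethylsilyloxy)oct-6-yn-2-one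
Conditions: MeMgBr, THF, 0 → 25 °C
Reagents that add atoms: methylmagnesium bromide, C[Mg]Br
Why: Grignard addition to a Weinreb amide stops at the chelated tetrahedral intermediate and gives the methyl ketone (C1, C2) on work-up.

Step 9
Reactants: 13 the methyl ketone; 3 (E)-4-bromo-3-methylbut-2-en-1-yl acetate
Product: 15 (2E,7R,9S)-9-(tert-butyldimethylsilyloxy)-12-(tert-butyldiphenylsilyloxy)-3,7-dimethyl-6-oxo-7-(triethylsilyloxy)dodec-2-en-10-yn-1-yl acetate, via lithium enolate 14 (not isolated)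
Conditions: LiN(i-Pr)2 (1.05 equiv), THF, −78 °C; then 3, DMPU, −78 → −40 °C
Reagents that add atoms: lithium diisopropylamide, [Li]N(C(C)C)C(C)C (lithium of 14 only)
Why: The ketone can enolise only toward its methyl group because C10 is quaternary, so kinetic deprotonation and SN2 alkylation with the primary allylic bromide should form C2–C3 regioselectively.

Step 10
Reactants: 15 the ketone
Product: 16 (2E,6R,7R,9S)-9-(tert-butyldimethylsilyloxy)-12-(tert-butyldiphenylsilyloxy)-6-hydroxy-3,7-dimethyl-7-(triethylsilyloxy)dodec-2-en-10-yn-1-yl acetate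
Conditions: (S)-Me-CBS oxazaborolidine (cat.), catecholborane, toluene, −78 → −40 °C
Reagents that add atoms: none
Why: Corey–Bakshi–Shibata reduction distinguishes the quaternary C10 side from the methylene side and should give the 1R carbinol under catalyst control; the centre only masks C1 as sp3 so that no five-membered ynone cyclisation can compete in step 15.

Step 11
Reactants: 16 the C1 carbinol
Product: 17 (2E,6R,7R,9S)-9-(tert-butyldimethylsilyloxy)-12-(tert-butyldiphenylsilyloxy)-3,7-dimethyl-6,7-bis(triethylsilyloxy)dodec-2-en-10-yn-1-yl acetate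
Conditions: TESOTf, 2,6-lutidine, CH2Cl2, −78 → 0 °C
Reagents that add atoms: triethylsilyl triflate, CC[Si](CC)(CC)OS(=O)(=O)C(F)(F)F
Why: Silyl triflate silylation protects the hindered secondary hydroxyl without an alkoxide, so neither silyl migration nor acetate cleavage should occur.

Step 12
Reactants: 17 the acetate
Product: 18 (2E,6R,7R,9S)-9-(tert-butyldimethylsilyloxy)-12-(tert-butyldiphenylsilyloxy)-3,7-dimethyl-6,7-bis(triethylsilyloxy)dodec-2-en-10-yn-1-ol
Conditions: K2CO3, MeOH, 0 °C
Reagents that add atoms: none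
Why: Mild transesterification removes the primary allylic acetate while the silyl ethers should survive carbonate in methanol at 0 °C.

Step 13
Reactants: 18 the allylic alcohol
Product: 19 [(2R,3R)-3-[(3R,4R,6S)-6-(tert-butyldimethylsilyloxy)-9-(tert-butyldiphenylsilyloxy)-4-methyl-3,4-bis(triethylsilyloxy)non-7-yn-1-yl]-3-methyloxiran-2-yl]methanol
Conditions: Ti(OiPr)4 (cat.), D-(−)-diethyl tartrate (cat.), t-BuOOH, 4 Å molecular sieves, CH2Cl2, −20 °C
Reagents that add atoms: tert-butyl hydroperoxide, CC(C)(C)OO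
Why: Sharpless asymmetric epoxidation of the E-trisubstituted allylic alcohol with the D-(−)-tartrate should give the (4R,5R)-oxirane under reagent control (the sense opposite to that of the L-(+)-tartrate); the remote centres have no say.

Step 14
Reactants: 19 the epoxy alcohol
Product: 20 (2S,3R)-3-[(3R,4R,6S)-6-(tert-butyldimethylsilyloxy)-9-(tert-butyldiphenylsilyloxy)-4-methyl-3,4-bis(triethylsilyloxy)non-7-yn-1-yl]-3-methyloxirane-2-carbaldehyde
Conditions: Dess–Martin periodinane, NaHCO3, CH2Cl2, 0 → 25 °C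
Reagents that add atoms: none
Why: Buffered Dess–Martin oxidation should give the epoxy aldehyde without epimerisation at C5 or epoxide opening (the descriptor at C5 changes only because C6 gains priority).

Step 15
Reactants: 20 the 4,5-epoxy ynal
Product: 22 (1R,4R,5R,6S,8S,10R)-8-(tert-butyldimethylsilyloxy)-13-(tert-butyldiphenylsilyloxy)-4,5-epoxy-1,10-bis(triethylsilyloxy)germacr-7(11)-en-12,6-olide, via oxanickelacyclopentene 21 (not isolated)
Conditions: Ni(cod)2 (1.1 equiv), IPr (1.1 equiv; 1,3-bis(2,6-diisopropylphenyl)imidazol-2-ylidene), toluene, 25 °C, slow addition of 20 to about 2 mM; then CO (1 atm), 25 °C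
Reagents that add atoms: carbon monoxide, [C-]#[O+]; bis(1,5-cyclooctadiene)nickel, C1=CCCC=CCC1.C1=CCCC=CCC1.[Ni], and IPr, CC(C)c1cccc(C(C)C)c1N1C=CN([C]1)c1c(C(C)C)cccc1C(C)C (both in 21 only)
Why: Proposed new method: zerovalent nickel carrying the bulky carbene IPr should couple the alkyne and the aldehyde of 20 oxidatively (C6–C7) to the oxanickelacyclopentene 21, whose Ni–C11 bond then inserts CO (C11–C12) and whose acyl nickel alkoxide reductively eliminates the O6–C12 bond, a hetero-Pauson–Khand-type [2+2+1]; the closest known reactions are the stoichiometric nickel-mediated alkyne–aldehyde coupling with carbonylation of the nickelacycle to a butenolide, nickel-catalysed reductive macrocyclisation of ynals, and hetero-Pauson–Khand cyclisation of ynals to butenolides fused to five- and six-membered rings. Ring A closes in the exo mode at the tether-bearing alkyne carbon C7 (C11 stays outside ring A), and ring B closes by CO insertion and C–O reductive elimination from the five-membered nickelacycle. C6 is the only new stereocentre and is set by C5 of the trans-epoxide under macrocyclic constraint: C7 must attack from the ring-interior face anti to the C5–O bond while the nickel-bound carbonyl oxygen points to the periphery and H6 eclipses C4 and its cis methyl group, which should give 6S (O6 syn to the epoxide oxygen), the sense also expected from chromium-mediated closures of 4,5-epoxygermacrane rings at this bond. Regioselectivity (C7, not C11) is secured by the bulky carbene, which keeps the smaller CH2OSi-bearing carbon next to nickel, and by the strain of the alternative bridged eleven-membered E-alkene. Chemoselectivity is secured by the substrate: C1 is an sp3 silyl ether, so no ynone or enyne can close a five-membered ring, and the aldehyde is far more reactive than the epoxide toward zerovalent nickel. Ring closure should win over oligomerisation through slow addition to stoichiometric nickel at high dilution and through the turn elements of the chain (trans-epoxide, quaternary C10).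

Step 16
Reactants: 22 the macrocyclic butenolide
Product: 23 (1R,4R,5R,6S,8S,10R)-8-(tert-butyldimethylsilyloxy)-13-(tert-butyldiphenylsilyloxy)-4,5-epoxy-1,10-dihydroxygermacr-7(11)-en-12,6-olide
Conditions: HF·pyridine, pyridine, THF, 0 → 25 °C
Reagents that add atoms: none
Why: Buffered HF·pyridine should cleave the two triethylsilyl ethers much faster than the secondary TBS and primary TBDPS ethers, and the near-neutral medium should spare the epoxide.

Step 17
Reactants: 23 the 1,10-diol
Product: 24 (4R,5R,6S,8S,10R)-8-(tert-butyldimethylsilyloxy)-13-(tert-butyldiphenylsilyloxy)-4,5-epoxy-10-hydroxy-1-oxogermacr-7(11)-en-12,6-olide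
Conditions: Dess–Martin periodinane, NaHCO3, CH2Cl2, 0 °C
Reagents that add atoms: none
Why: Dess–Martin oxidation converts the secondary C1 carbinol into the ketone while the tertiary C10 hydroxyl cannot be oxidised; this erases the temporary stereocentre and removes the hydroxyl that could open the epoxide across the ring.

Step 18
Reactants: 24 the α-ketol
Product: 25 (4R,5R,6S,8S,10R)-4,5-epoxy-8,10,13-trihydroxy-1-oxogermacr-7(11)-en-12,6-olide
Conditions: TBAF, AcOH (1:1), THF, 25 °C
Reagents that add atoms: none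
Why: Acetic-acid-buffered fluoride removes the TBS and TBDPS ethers without the basicity that would deprotonate C6 of the butenolide next to the epoxide.

Step 19
Reactants: 25 the keto triol
Product: 26 (4R,5R,6S,8S,10R)-13-acetoxy-4,5-epoxy-8,10-dihydroxy-1-oxogermacr-7(11)-en-12,6-olide
Conditions: AcCl (1.05 equiv), 2,4,6-collidine, CH2Cl2, −78 °C
Reagents that add atoms: acetyl chloride, CC(Cl)=O
Why: Acetyl chloride with collidine at low temperature should acylate the primary allylic hydroxyl selectively over the secondary and tertiary ones on steric grounds.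

Step 20
Reactants: 26 the 13-acetate
Product: 27 (4R,5R,6S,8S,10R)-13-acetoxy-8-angeloyloxy-4,5-epoxy-10-hydroxy-1-oxogermacr-7(11)-en-12,6-olide
Conditions: angelic acid, 2,4,6-trichlorobenzoyl chloride, Et3N, toluene, 25 °C; then 26, toluene, 80 °C
Reagents that add atoms: angelic acid, C/C=C(/C)C(O)=O
Why: Yamaguchi-type mixed anhydride esterification without a nucleophilic catalyst should transfer the angeloyl group to the secondary C8 hydroxyl with the Z geometry retained; the tertiary hydroxyl does not react.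

Step 21
Reactants: 27 the angelate
Product: 28 the target, (4R,5R,6S,8S,10R)-10,13-diacetoxy-8-angeloyloxy-4,5-epoxy-1-oxogermacr-7(11)-en-12,6-olide
Conditions: Ac2O, DMAP (cat.), Et3N, CH2Cl2, 25 → 40 °C
Reagents that add atoms: acetic anhydride, CC(=O)OC(C)=O
Why: DMAP-catalysed acetylation of the tertiary α-ketol hydroxyl completes the target; no stereocentre is touched.

**Compound list**

1 | prenyl acetate | CC(C)=CCOC(C)=O | starting material
2 | (E)-4-hydroxy-3-methylbut-2-en-1-yl acetate | CC(=O)OC/C=C(\C)CO | intermediate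
3 | (E)-4-bromo-3-methylbut-2-en-1-yl acetate | CC(=O)OC/C=C(\C)CBr | intermediate
4 | (R)-citramalic acid | C[C@@](O)(CC(=O)O)C(=O)O | starting material
5 | 2-[(4R)-2,2,4-trimethyl-5-oxo-1,3-dioxolan-4-yl]acetic acid | C[C@]1(CC(=O)O)OC(C)(C)OC1=O | intermediate
6 | tert-butyl(diphenyl)(prop-2-yn-1-yloxy)silane | C#CCO[Si](c1ccccc1)(c1ccccc1)C(C)(C)C | starting material
7 | 2-[(4R)-2,2,4-trimethyl-5-oxo-1,3-dioxolan-4-yl]acetyl chloride | C[C@]1(CC(=O)Cl)OC(C)(C)OC1=O | intermediate
8 | ynone (C8 ketone, C7≡C11 alkyne, C13 OTBDPS, dioxolanone at C10/C1) | C[C@]1(CC(=O)C#CCO[Si](c2ccccc2)(c2ccccc2)C(C)(C)C)OC(C)(C)OC1=O | intermediate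
9 | (8S)-propargylic alcohol of 8 | C[C@]1(C[C@H](O)C#CCO[Si](c2ccccc2)(c2ccccc2)C(C)(C)C)OC(C)(C)OC1=O | intermediate
10 | dihydroxy Weinreb amide (C1 amide, 10R tertiary OH, 8S OH) | CON(C)C(=O)[C@](C)(O)C[C@H](O)C#CCO[Si](c1ccccc1)(c1ccccc1)C(C)(C)C | intermediate
11 | mono-TBS ether of 10 (O8 TBS, O10 free) | CON(C)C(=O)[C@](C)(O)C[C@H](O[Si](C)(C)C(C)(C)C)C#CCO[Si](c1ccccc1)(c1ccccc1)C(C)(C)C | intermediate
12 | Weinreb amide with O8 TBS and O10 TES | CON(C)C(=O)[C@](C)(O[Si](CC)(CC)CC)C[C@H](O[Si](C)(C)C(C)(C)C)C#CCO[Si](c1ccccc1)(c1ccccc1)C(C)(C)C | intermediate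
13 | methyl ketone (C1 carbonyl, C2 methyl) | CC(=O)[C@](C)(O[Si](CC)(CC)CC)C[C@H](O[Si](C)(C)C(C)(C)C)C#CCO[Si](c1ccccc1)(c1ccccc1)C(C)(C)C | intermediate
14 | lithium enolate of 13 | [Li]OC(=C)[C@](C)(O[Si](CC)(CC)CC)C[C@H](O[Si](C)(C)C(C)(C)C)C#CCO[Si](c1ccccc1)(c1ccccc1)C(C)(C)C | intermediate
15 | C1 ketone with the C2–C6 arm (E-alkene, O6 acetate) | CC(=O)OC/C=C(\C)CCC(=O)[C@](C)(O[Si](CC)(CC)CC)C[C@H](O[Si](C)(C)C(C)(C)C)C#CCO[Si](c1ccccc1)(c1ccccc1)C(C)(C)C | intermediate
16 | (1R)-carbinol of 15 | CC(=O)OC/C=C(\C)CC[C@@H](O)[C@](C)(O[Si](CC)(CC)CC)C[C@H](O[Si](C)(C)C(C)(C)C)C#CCO[Si](c1ccccc1)(c1ccccc1)C(C)(C)C | intermediate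
17 | O1 TES ether of 16 | CC(=O)OC/C=C(\C)CC[C@@H](O[Si](CC)(CC)CC)[C@](C)(O[Si](CC)(CC)CC)C[C@H](O[Si](C)(C)C(C)(C)C)C#CCO[Si](c1ccccc1)(c1ccccc1)C(C)(C)C | intermediate
18 | C6 allylic alcohol | OC/C=C(\C)CC[C@@H](O[Si](CC)(CC)CC)[C@](C)(O[Si](CC)(CC)CC)C[C@H](O[Si](C)(C)C(C)(C)C)C#CCO[Si](c1ccccc1)(c1ccccc1)C(C)(C)C | intermediate
19 | (4R,5R)-epoxy alcohol | OC[C@H]1O[C@]1(C)CC[C@@H](O[Si](CC)(CC)CC)[C@](C)(O[Si](CC)(CC)CC)C[C@H](O[Si](C)(C)C(C)(C)C)C#CCO[Si](c1ccccc1)(c1ccccc1)C(C)(C)C | intermediate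
20 | 4,5-epoxy ynal (C6 aldehyde) | O=C[C@H]1O[C@]1(C)CC[C@@H](O[Si](CC)(CC)CC)[C@](C)(O[Si](CC)(CC)CC)C[C@H](O[Si](C)(C)C(C)(C)C)C#CCO[Si](c1ccccc1)(c1ccccc1)C(C)(C)C | intermediate
21 | oxanickelacyclopentene (IPr-bound divalent nickel bridging O6 and C11) | CC(C)(C)[Si](C)(C)O[C@H]1C[C@@](C)(O[Si](CC)(CC)CC)[C@H](O[Si](CC)(CC)CC)CC[C@@]2(C)O[C@@H]2[C@H]2O[Ni](=C3N(c4c(C(C)C)cccc4C(C)C)C=CN3c3c(C(C)C)cccc3C(C)C)C(CO[Si](c3ccccc3)(c3ccccc3)C(C)(C)C)=C12 | intermediate
22 | macrocyclic butenolide, fully silylated | CC(C)(C)[Si](C)(C)O[C@H]1C[C@@](C)(O[Si](CC)(CC)CC)[C@H](O[Si](CC)(CC)CC)CC[C@@]2(C)O[C@@H]2[C@H]2OC(=O)C(CO[Si](c3ccccc3)(c3ccccc3)C(C)(C)C)=C12 | intermediate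
23 | 1,10-diol | CC(C)(C)[Si](C)(C)O[C@H]1C[C@@](C)(O)[C@H](O)CC[C@@]2(C)O[C@@H]2[C@H]2OC(=O)C(CO[Si](c3ccccc3)(c3ccccc3)C(C)(C)C)=C12 | intermediate
24 | 1-oxo-10-hydroxy compound (α-ketol) | CC(C)(C)[Si](C)(C)O[C@H]1C[C@@](C)(O)C(=O)CC[C@@]2(C)O[C@@H]2[C@H]2OC(=O)C(CO[Si](c3ccccc3)(c3ccccc3)C(C)(C)C)=C12 | intermediate
25 | keto triol | O[C@H]1C[C@@](C)(O)C(=O)CC[C@@]2(C)O[C@@H]2[C@H]2OC(=O)C(CO)=C12 | intermediate
26 | 13-acetate | O[C@H]1C[C@@](C)(O)C(=O)CC[C@@]2(C)O[C@@H]2[C@H]2OC(=O)C(COC(C)=O)=C12 | intermediate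
27 | 8-angelate 13-acetate | C/C=C(/C)C(=O)O[C@H]1C[C@@](C)(O)C(=O)CC[C@@]2(C)O[C@@H]2[C@H]2OC(=O)C(COC(C)=O)=C12 | intermediate
28 | CNP0175424.2 | C/C=C(/C)C(=O)O[C@H]1C[C@@](C)(OC(C)=O)C(=O)CC[C@@]2(C)O[C@@H]2[C@H]2OC(=O)C(COC(C)=O)=C12 | target

**Counts**

Total step count: 21. Longest linear sequence: 19 steps (steps 3 to 21, from (R)-citramalic acid).

**Steps most likely to fail**

1. Step 15 (Proposed new method). What may go wrong: oligomerisation instead of ten-membered ring closure; coupling at C11 (endo mode); nickel insertion into the epoxide C5–O bond beside the aldehyde; loss of the C13 silyloxy group by β-elimination from the nickelacycle; or poor facial selectivity at C6. Fallback: the two bonds are made in separate, known operations. Setting out from allylic alcohol 18, the alkyne is complexed with Ti(OiPr)4/i-PrMgCl (titanacyclopropene F1, not isolated). CO2 then inserts at the less hindered C11–Ti bond (oxatitanacyclopentenone F2, not isolated), and iodinolysis gives the (Z)-β-iodo acid F3, in which C11–C12 already exists. TMSCHN2 gives the methyl ester F4. Sharpless epoxidation as in step 13 gives the epoxy alcohol F5, and Dess–Martin oxidation gives the epoxy aldehyde F6. An intramolecular Nozaki–Hiyama–Kishi addition (CrCl2, NiCl2 cat., DMSO/THF, high dilution) then closes C6–C7, and the resulting alkoxide lactonises onto the cis ester. This returns to the route at 22.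

2. Step 20. What may go wrong: isomerisation of the angeloyl group to the tigloyl group during activation or acyl transfer, or no acylation of the hindered C8 hydroxyl. Fallback: the Z-alkene is built after the acylation. Setting out from 26, DCC/DMAP esterification with 2-[bis(2,2,2-trifluoroethoxy)phosphoryl]propanoic acid gives the phosphonate ester F7 (both epimers at the phosphonate carbon). Still–Gennari olefination with acetaldehyde (K2CO3, 18-crown-6, toluene, −20 °C) should then give the Z-2-methylbut-2-enoate. This returns to the route at 27.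

3. Step 21. What may go wrong: slow acetylation of the hindered tertiary α-ketol hydroxyl, so that forcing conditions cause Z/E isomerisation of the angelate by DMAP addition–elimination, or base-triggered opening of the epoxide from C6. Fallback: the order is changed so that the tertiary acetate exists before the angelate. Setting out from 24, Ac2O/DMAP/Et3N (40 °C) gives the 10-acetate F8. TBAF/AcOH gives the diol F9, and AcCl/collidine at −78 °C gives the 10,13-diacetate F10. Yamaguchi angeloylation as in step 20 then gives the target, returning to the route at 28.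

**Further compounds**

F1 | step 15 | titanacyclopropene of 18 (chloromagnesium alkoxide at O6) | Cl[Mg]OC/C=C(\C)CC[C@@H](O[Si](CC)(CC)CC)[C@](C)(O[Si](CC)(CC)CC)C[C@H](O[Si](C)(C)C(C)(C)C)C1=C(CO[Si](c2ccccc2)(c2ccccc2)C(C)(C)C)[Ti]1(OC(C)C)OC(C)C
F2 | step 15 | oxatitanacyclopentenone (Ti on C7, carboxylate on C11) | Cl[Mg]OC/C=C(\C)CC[C@@H](O[Si](CC)(CC)CC)[C@](C)(O[Si](CC)(CC)CC)C[C@H](O[Si](C)(C)C(C)(C)C)C1=C(CO[Si](c2ccccc2)(c2ccccc2)C(C)(C)C)C(=O)O[Ti]1(OC(C)C)OC(C)C
F3 | step 15 | (Z)-β-iodo acid (iodine on C7, CO2H on C11) | OC/C=C(\C)CC[C@@H](O[Si](CC)(CC)CC)[C@](C)(O[Si](CC)(CC)CC)C[C@H](O[Si](C)(C)C(C)(C)C)/C(I)=C(\CO[Si](c1ccccc1)(c1ccccc1)C(C)(C)C)C(=O)O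
F4 | step 15 | methyl ester of F3 | OC/C=C(\C)CC[C@@H](O[Si](CC)(CC)CC)[C@](C)(O[Si](CC)(CC)CC)C[C@H](O[Si](C)(C)C(C)(C)C)/C(I)=C(\CO[Si](c1ccccc1)(c1ccccc1)C(C)(C)C)C(=O)OC
F5 | step 15 | (4R,5R)-epoxy alcohol of F4 | OC[C@H]1O[C@]1(C)CC[C@@H](O[Si](CC)(CC)CC)[C@](C)(O[Si](CC)(CC)CC)C[C@H](O[Si](C)(C)C(C)(C)C)/C(I)=C(\CO[Si](c1ccccc1)(c1ccccc1)C(C)(C)C)C(=O)OC
F6 | step 15 | epoxy aldehyde of F5 | O=C[C@H]1O[C@]1(C)CC[C@@H](O[Si](CC)(CC)CC)[C@](C)(O[Si](CC)(CC)CC)C[C@H](O[Si](C)(C)C(C)(C)C)/C(I)=C(\CO[Si](c1ccccc1)(c1ccccc1)C(C)(C)C)C(=O)OC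
F7 | step 20 | 8-O-[2-[bis(2,2,2-trifluoroethoxy)phosphoryl]propanoyl] ester of 26 | CC(C(=O)O[C@H]1C[C@@](C)(O)C(=O)CC[C@@]2(C)O[C@@H]2[C@H]2OC(=O)C(COC(C)=O)=C12)P(=O)(OCC(F)(F)F)OCC(F)(F)F
F8 | step 21 | 10-acetate of 24 | CC(C)(C)[Si](C)(C)O[C@H]1C[C@@](C)(OC(C)=O)C(=O)CC[C@@]2(C)O[C@@H]2[C@H]2OC(=O)C(CO[Si](c3ccccc3)(c3ccccc3)C(C)(C)C)=C12
F9 | step 21 | 10-acetoxy-8,13-diol | O[C@H]1C[C@@](C)(OC(C)=O)C(=O)CC[C@@]2(C)O[C@@H]2[C@H]2OC(=O)C(CO)=C12
F10 | step 21 | 10,13-diacetoxy-8-ol | O[C@H]1C[C@@](C)(OC(C)=O)C(=O)CC[C@@]2(C)O[C@@H]2[C@H]2OC(=O)C(COC(C)=O)=C12
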